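**Strategy**

Ring atoms C3, C4=C5 and C6 of the 1,2-dioxine, oxygenated at C3 and C6, are the four carbons of a furan, and the peroxyketal carbon C6 is a masked ketone. Everything rests on cutting the C16 chain from C6: 2-furyllithium, an acyl-anion equivalent, is alkylated with 1-bromohexadecane, so that the metalated furan carbon becomes C6. Oxidative dearomatization then opens the ring to a 4-oxo-2-enal, a Wittig step adds C1 and C2, and an iminium-catalysed asymmetric conjugate peroxidation sets C3. Light in acidic methanol finally turns the E-enone to Z, closes the O–O ring on the ketone and forms the methyl ketal. The key-step precursors are furan and the alkyl bromide.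

Key step: step 1

Remark: the C6 ketal centre of such methoxy-dioxines epimerizes in acidic methanol through the peroxycarbenium ion, so only C3 is controlled absolutely and C6 is taken from that equilibrium; the (3S,6S) epimer that forms beside the target in step 8 is removed by chromatography and returned to the same acidic methanol. The sense of induction in step 5 is assigned from the usual shielding model of diarylprolinol silyl ether iminium ions.

**Route**

Step 1
Reactants: 1 furan; 2 1-bromohexadecane
Product: 4 2-hexadecylfuran, via 2-furyllithium 3 (not isolated)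
Conditions: n-BuLi, THF, 0 °C; then 2, DMPU, 0 °C to rt
Reagents that add atoms: none
Why: n-BuLi removes the most acidic ring proton of furan at C2, next to the ring oxygen, and the resulting 2-furyllithium 3 displaces bromide from the primary bromide 2 in an SN2 reaction, which forms the bond between the chain CH2 and the carbon that becomes the peroxyketal carbon C6. The closest known reaction type is the alkylation of 2-lithiofurans with primary alkyl halides, an acyl-anion umpolung in which the furan stands for a cis-4-oxo-2-enal. The step closes no ring and creates no stereocentre; the furan ring it leaves intact supplies C3 to C6 of the dioxine. The selectivity needed is monolithiation at C2 and substitution instead of E2 elimination of the long-chain bromide. Excess furan, the unhindered primary electrophile and the polar cosolvent DMPU should secure both.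

Step 2
Reactants: 4 2-hexadecylfuran
Product: 6 (2E)-4-oxoicos-2-enal, via Z-enal 5 (not isolated)
Conditions: NBS, NaHCO3, acetone/H2O (10:1), −15 °C; then pyridine, rt
Reagents that add atoms: water, O
Why: Oxidative dearomatizing ring opening of a furan to a cis-enedione: NBS brominates an α-carbon, water adds to the oxocarbenium ion and loss of HBr opens the 2,5-dihydrofuran to the cis-4-oxo-2-enal 5, which pyridine should equilibrate to the more stable trans isomer by reversible conjugate addition, the ketone carbon being the former furan C2 that carries the chain.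

Step 3
Reactants: 6 (2E)-4-oxoicos-2-enal; 7 (triphenylphosphoranylidene)acetaldehyde
Product: 8 (2E,4E)-6-oxodocosa-2,4-dienal
Conditions: CH2Cl2, rt, 1.0 equiv of 7 added slowly
Reagents that add atoms: none
Why: Wittig olefination with a stabilized formylmethylene ylide, which should condense with the aldehyde and not with the ketone and give the new C2=C3 double bond E, slow addition of one equivalent keeping the less electrophilic product dienal from reacting again.

Step 4
Reactants: 9 2,3-dimethylbut-2-ene
Product: 10 2-methoxypropan-2-yl hydroperoxide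
Conditions: O3, MeOH/CH2Cl2, −78 °C; N2 purge; used as a solution
Reagents that add atoms: ozone, [O-][O+]=O; methanol, CO
Why: Criegee ozonolysis, in which cycloreversion of the primary ozonide gives acetone and acetone carbonyl oxide and methanol traps the latter as the α-methoxy hydroperoxide, a peroxide nucleophile whose ketal cap is removed later by acid.

Step 5
Reactants: 8 (2E,4E)-6-oxodocosa-2,4-dienal; 10 2-methoxypropan-2-yl hydroperoxide
Product: 11 (3S,4E)-3-[(2-methoxypropan-2-yl)peroxy]-6-oxodocos-4-enal
Conditions: (S)-2-{bis[3,5-bis(trifluoromethyl)phenyl](trimethylsilyloxy)methyl}pyrrolidine (20 mol %), PhCO2H (10 mol %), toluene, −10 °C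
Reagents that add atoms: none
Why: Amine-catalysed asymmetric conjugate peroxidation of an enal (oxa-Michael addition through iminium activation), in which the s-trans E-iminium ion is shielded on the face of the diaryl(silyloxy)methyl group so that the hydroperoxide should add to the β-carbon C3 from the open face and set the (3S) centre, while C5 is deactivated for 1,6-attack by the adjacent ketone.

Step 6
Reactants: 11 (3S,4E)-3-[(2-methoxypropan-2-yl)peroxy]-6-oxodocos-4-enal
Product: 12 (3S,4E)-3-[(2-methoxypropan-2-yl)peroxy]-6-oxodocos-4-enoic acid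
Conditions: NaClO2, NaH2PO4/Na2HPO4 (pH about 6), 2-methylbut-2-ene, t-BuOH/H2O, 0 °C
Reagents that add atoms: sodium chlorite, [Na+].[O-]Cl=O
Why: Pinnick oxidation, in which chlorous acid adds to the aldehyde and fragments to the acid under buffered conditions that should leave the peroxyketal, the enone and the C3 centre untouched, 2-methylbut-2-ene scavenging the hypochlorous acid formed.

Step 7
Reactants: 12 (3S,4E)-3-[(2-methoxypropan-2-yl)peroxy]-6-oxodocos-4-enoic acid
Product: 13 methyl (3S,4E)-3-[(2-methoxypropan-2-yl)peroxy]-6-oxodocos-4-enoate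
Conditions: TMSCHN2, MeOH/toluene (1:4), 0 °C
Reagents that add atoms: (trimethylsilyl)diazomethane, C[Si](C)(C)C=[N+]=[N-]
Why: Esterification with a diazoalkane, in which protonation of the reagent by the acid and SN2 attack of the carboxylate give the methyl ester without acid or base strong enough to cleave the peroxyketal or to eliminate the β-peroxide.

Step 8
Reactants: 13 methyl (3S,4E)-3-[(2-methoxypropan-2-yl)peroxy]-6-oxodocos-4-enoate
Product: 17 methyl 2-[(3S,6R)-6-hexadecyl-6-methoxy-3,6-dihydro-1,2-dioxin-3-yl]acetate, via E-hydroperoxy enone 14 (not isolated), via Z-hydroperoxy enone 15 (not isolated), via dioxinol 16 (not isolated)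
Conditions: TsOH·H2O (10 mol %), MeOH, 0 °C, dark; then hν (350 nm, Pyrex), rt; chromatography
Reagents that add atoms: methanol, CO
Why: Photochemical E/Z isomerization of an enone followed by peroxyketalization, in which acid methanolysis frees the hydroperoxide 14, n→π* excitation gives the Z-enone 15 whose hydroperoxide closes on the ketone by 6-exo-trig addition to the dioxinol 16, and acid-catalysed exchange through the planar peroxycarbenium ion gives the methyl ketal, C3 being untouched and C6 being set under equilibrating conditions so that 17 is separated by chromatography from its (3S,6S) epimer, which is returned to the same acidic methanol.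

**Compound list**

1 | furan | c1ccoc1 | starting material
2 | 1-bromohexadecane | CCCCCCCCCCCCCCCCBr | starting material
3 | 2-furyllithium | [Li]c1ccco1 | intermediate
4 | 2-hexadecylfuran | CCCCCCCCCCCCCCCCc1ccco1 | intermediate
5 | (2Z)-4-oxoicos-2-enal | O=C/C=C\C(=O)CCCCCCCCCCCCCCCC | intermediate
6 | (2E)-4-oxoicos-2-enal | O=C/C=C/C(=O)CCCCCCCCCCCCCCCC | intermediate
7 | (triphenylphosphoranylidene)acetaldehyde | O=CC=P(c1ccccc1)(c1ccccc1)c1ccccc1 | starting material
8 | (2E,4E)-6-oxodocosa-2,4-dienal | O=C/C=C/C=C/C(=O)CCCCCCCCCCCCCCCC | intermediate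
9 | 2,3-dimethylbut-2-ene | CC(C)=C(C)C | starting material
10 | 2-methoxypropan-2-yl hydroperoxide | COC(C)(C)OO | intermediate
11 | (3S,4E)-3-[(2-methoxypropan-2-yl)peroxy]-6-oxodocos-4-enal | O=CC[C@H](OOC(C)(C)OC)/C=C/C(=O)CCCCCCCCCCCCCCCC | intermediate
12 | (3S,4E)-3-[(2-methoxypropan-2-yl)peroxy]-6-oxodocos-4-enoic acid | OC(=O)C[C@H](OOC(C)(C)OC)/C=C/C(=O)CCCCCCCCCCCCCCCC | intermediate
13 | methyl (3S,4E)-3-[(2-methoxypropan-2-yl)peroxy]-6-oxodocos-4-enoate | COC(=O)C[C@H](OOC(C)(C)OC)/C=C/C(=O)CCCCCCCCCCCCCCCC | intermediate
14 | methyl (3S,4E)-3-hydroperoxy-6-oxodocos-4-enoate | COC(=O)C[C@H](OO)/C=C/C(=O)CCCCCCCCCCCCCCCC | intermediate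
15 | methyl (3S,4Z)-3-hydroperoxy-6-oxodocos-4-enoate | COC(=O)C[C@H](OO)/C=C\C(=O)CCCCCCCCCCCCCCCC | intermediate
16 | methyl 2-[(3S)-6-hexadecyl-6-hydroxy-3,6-dihydro-1,2-dioxin-3-yl]acetate (both C6 anomers) | COC(=O)C[C@@H]1OOC(O)(CCCCCCCCCCCCCCCC)C=C1 | intermediate
17 | methyl 2-[(3S,6R)-6-hexadecyl-6-methoxy-3,6-dihydro-1,2-dioxin-3-yl]acetate | CCCCCCCCCCCCCCCC[C@]1(OC)C=C[C@H](CC(=O)OC)OO1 | target

**Step count and risks**

Total step count: 8. Longest linear sequence: 7 steps (steps 1, 2, 3, 5, 6, 7, 8); step 4 prepares the peroxide reagent in a side branch.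

The three steps most likely to fail:

1. Step 5. The extended, flat dienyl iminium ion with its remote ketone may give the catalyst too little facial differentiation, so that the peroxide adds to C3 with low enantiocontrol. The fallback replaces catalyst control by resolution and sets out from 8. Hydroperoxide 10 is added under pyrrolidine/PhCO2H catalysis without stereocontrol to give racemic (4E)-3-[(2-methoxypropan-2-yl)peroxy]-6-oxodocos-4-enal F1. The conditions of steps 6 and 7 then give racemic (4E)-3-[(2-methoxypropan-2-yl)peroxy]-6-oxodocos-4-enoic acid F2 and racemic methyl (4E)-3-[(2-methoxypropan-2-yl)peroxy]-6-oxodocos-4-enoate F3. PPTS in methanol frees racemic methyl (4E)-3-hydroperoxy-6-oxodocos-4-enoate F4. This is re-ketalized with the chiral enol ether (1S,2R)-2-phenylcyclohexyl prop-1-en-2-yl ether (PPTS, CH2Cl2) to diastereomeric perketals. Chromatography isolates the (3S) isomer, methyl (3S,4E)-6-oxo-3-{[2-{[(1S,2R)-2-phenylcyclohexyl]oxy}propan-2-yl]peroxy}docos-4-enoate F5. F5 is submitted to the conditions of step 8, where acidic methanol releases 14, and the route is rejoined at 14.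

2. Step 8. Photolytic cleavage of the O–O bond or acid-promoted fragmentation of the free allylic hydroperoxide may outrun the E-to-Z isomerization that feeds the ring closure. The fallback carries the cis geometry of the furan through instead of making it with light and sets out from 5. Step 2 is run without the pyridine treatment and the crude Z-enal 5 is condensed directly with 7 to give (2E,4Z)-6-oxodocosa-2,4-dienal F6. The conditions of steps 5, 6 and 7 then give (3S,4Z)-3-[(2-methoxypropan-2-yl)peroxy]-6-oxodocos-4-enal F7, (3S,4Z)-3-[(2-methoxypropan-2-yl)peroxy]-6-oxodocos-4-enoic acid F8 and methyl (3S,4Z)-3-[(2-methoxypropan-2-yl)peroxy]-6-oxodocos-4-enoate F9. TsOH in methanol in the dark removes the ketal cap and rejoins the route at 15, which closes to 16 and 17 without irradiation.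

3. Step 3. The product dienal may compete with 6 for the ylide (over-homologation), and the doubly activated 4-oxo-2-enal may oligomerize by conjugate addition. The fallback uses a masked two-carbon ylide and sets out from 6. Wittig reaction with (1,3-dioxolan-2-ylmethyl)triphenylphosphonium bromide and LiOMe in DMF gives (3E)-1-(1,3-dioxolan-2-yl)henicosa-1,3-dien-5-one F10 as a mixture of isomers at the new double bond; its acetal cannot react a second time. Aqueous HCl in THF with a trace of iodine hydrolyses the acetal and equilibrates the new double bond to E, rejoining the route at 8.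

**Further compounds**

F1 | step 5 | racemic (4E)-3-[(2-methoxypropan-2-yl)peroxy]-6-oxodocos-4-enal | O=CCC(OOC(C)(C)OC)/C=C/C(=O)CCCCCCCCCCCCCCCC
F2 | step 5 | racemic (4E)-3-[(2-methoxypropan-2-yl)peroxy]-6-oxodocos-4-enoic acid | OC(=O)CC(OOC(C)(C)OC)/C=C/C(=O)CCCCCCCCCCCCCCCC
F3 | step 5 | racemic methyl (4E)-3-[(2-methoxypropan-2-yl)peroxy]-6-oxodocos-4-enoate | COC(=O)CC(OOC(C)(C)OC)/C=C/C(=O)CCCCCCCCCCCCCCCC
F4 | step 5 | racemic methyl (4E)-3-hydroperoxy-6-oxodocos-4-enoate | COC(=O)CC(OO)/C=C/C(=O)CCCCCCCCCCCCCCCC
F5 | step 5 | methyl (3S,4E)-6-oxo-3-{[2-{[(1S,2R)-2-phenylcyclohexyl]oxy}propan-2-yl]peroxy}docos-4-enoate | COC(=O)C[C@H](OOC(C)(C)O[C@H]1CCCC[C@@H]1c1ccccc1)/C=C/C(=O)CCCCCCCCCCCCCCCC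
F6 | step 8 | (2E,4Z)-6-oxodocosa-2,4-dienal | O=C/C=C/C=C\C(=O)CCCCCCCCCCCCCCCC
F7 | step 8 | (3S,4Z)-3-[(2-methoxypropan-2-yl)peroxy]-6-oxodocos-4-enal | O=CC[C@H](OOC(C)(C)OC)/C=C\C(=O)CCCCCCCCCCCCCCCC
F8 | step 8 | (3S,4Z)-3-[(2-methoxypropan-2-yl)peroxy]-6-oxodocos-4-enoic acid | OC(=O)C[C@H](OOC(C)(C)OC)/C=C\C(=O)CCCCCCCCCCCCCCCC
F9 | step 8 | methyl (3S,4Z)-3-[(2-methoxypropan-2-yl)peroxy]-6-oxodocos-4-enoate | COC(=O)C[C@H](OOC(C)(C)OC)/C=C\C(=O)CCCCCCCCCCCCCCCC
F10 | step 3 | (3E)-1-(1,3-dioxolan-2-yl)henicosa-1,3-dien-5-one | O=C(CCCCCCCCCCCCCCCC)/C=C/C=CC1OCCO1
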